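The 3,7-dioxabicyclo[3.3.0]octane core is numbered C1 (tertiary carbinol), C2 (guaiacyl CH), O3, C4, C5, C6 (veratryl CH), O7, C8. Ring A (C1, C2, O3, C4, C5) and ring B (C1, C5, C6, O7, C8) have the C1–C5 bond in common, and the benzylic carbon C2 is joined to O3. Cutting C1–C5 and C2–O3 leads to an acyclic ether: a C4–C5 epoxide beside the carbinol carbon C6, whose oxygen O7 carries a 2-alkoxy-3-arylallyl group (C8, C1=C2). One titanocene-catalysed radical isomerisation closes both rings and sets C1, C2 and C5 from C6 alone, keeping the C1 oxygen. Protection is fluoride-labile, because the core itself holds two benzylic ethers.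

Key step: step 9

Remark on protecting groups: C2–O3 and C6–O7 are benzylic ethers, and C2–O3 becomes a 4-hydroxybenzylic ether once the phenol is free. Benzyl-type groups, which need hydrogenolysis, acid or oxidation for removal, are therefore not used. The C1 oxygen is carried as a (triisopropylsilyloxy)methyl (TOM) acetal and the phenol as a triisopropylsilyl ether, so one fluoride treatment ends the synthesis.

Remark on stereochemistry: only C6 of the precursor matters, since C5 becomes a radical in step 9; the geometry of the C1=C2 alkene is likewise erased.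

Assumption: TOM-Cl and D-(−)-diisopropyl tartrate are taken as commercial.

Step 1
Reactants: 1 veratraldehyde (3,4-dimethoxybenzaldehyde); 2 vinylmagnesium bromide
Product: 3 rac-1-(3,4-dimethoxyphenyl)prop-2-en-1-ol
Conditions: THF, 0 °C → rt; aq NH4Cl
Reagents that add atoms: none
Why: Grignard 1,2-addition to the aldehyde; the carbinol centre (later C6) forms as the racemate and is resolved in step 2.

Step 2
Reactants: 3 rac-1-(3,4-dimethoxyphenyl)prop-2-en-1-ol
Product: 4 (R)-(3,4-dimethoxyphenyl)[(2S)-oxiran-2-yl]methanol (erythro)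
Conditions: Ti(OiPr)4 (0.2 equiv), D-(−)-diisopropyl tartrate (0.3 equiv), t-BuOOH (0.45 equiv, isooctane), 4 Å MS, CH2Cl2, −20 °C
Reagents that add atoms: tert-butyl hydroperoxide, CC(C)(C)OO
Why: Sharpless kinetic resolution by titanium–tartrate epoxidation: with the D-(−)-tartrate the (S)-enantiomer of 3 should be epoxidised much faster, on the alkene face the tartrate dictates (C5 becomes S) and erythro to the hydroxyl, so that C6 is R in 4 (same spatial arrangement as in (S)-3, the epoxide carbon now outranking the aryl group); the oxidant is limiting and the remaining (R)-enantiomer of 3 is removed by chromatography.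

Step 3
Reactants: 5 vanillin
Product: 6 3-methoxy-4-[(triisopropylsilyl)oxy]benzaldehyde
Conditions: i-Pr3SiCl, imidazole, DMF, rt
Reagents that add atoms: triisopropylsilyl chloride, CC(C)[Si](Cl)(C(C)C)C(C)C
Why: Imidazole-assisted O-silylation of the phenol (substitution at silicon); the bulky silyl ether should withstand the amide base, hydride and alkoxide used later, and no stereocentre is involved.

Step 4
Reactants: 7 methyl glycolate
Product: 8 methyl 2-{[(triisopropylsilyl)oxy]methoxy}acetate
Conditions: i-Pr3SiOCH2Cl (TOM-Cl), i-Pr2NEt, CH2Cl2, 0 °C → rt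
Reagents that add atoms: (triisopropylsiloxy)methyl chloride, ClCO[Si](C(C)C)(C(C)C)C(C)C
Why: O-alkylation of the primary alcohol by the chloromethyl ether through its oxocarbenium ion, the same reaction type as MOM or SEM protection; no stereocentre.

Step 5
Reactants: 8 methyl 2-{[(triisopropylsilyl)oxy]methoxy}acetate; 6 3-methoxy-4-[(triisopropylsilyl)oxy]benzaldehyde
Product: 11 methyl (Z)-3-{3-methoxy-4-[(triisopropylsilyl)oxy]phenyl}-2-{[(triisopropylsilyl)oxy]methoxy}prop-2-enoate, via lithium aldolate 9 (not isolated), via mesylate 10 (not isolated)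
Conditions: LiN(SiMe3)2, THF, −78 °C; 6; MsCl, −78 → 0 °C; DBU, 0 °C → rt
Reagents that add atoms: none
Why: Glycolate aldol addition, O-mesylation and E1cB elimination in one flask; the two aldol stereocentres are erased, and the Z alkene (aryl trans to the ester) is expected as the more stable isomer.

Step 6
Reactants: 11 methyl (Z)-3-{3-methoxy-4-[(triisopropylsilyl)oxy]phenyl}-2-{[(triisopropylsilyl)oxy]methoxy}prop-2-enoate
Product: 12 (Z)-3-{3-methoxy-4-[(triisopropylsilyl)oxy]phenyl}-2-{[(triisopropylsilyl)oxy]methoxy}prop-2-en-1-ol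
Conditions: i-Bu2AlH (2.2 equiv), CH2Cl2, −78 °C; aq potassium sodium tartrate
Reagents that add atoms: none
Why: 1,2-Reduction of the unsaturated ester by the aluminium hydride at low temperature, which should leave the enol acetal, the silyl ether and the alkene geometry untouched.

Step 7
Reactants: 12 (Z)-3-{3-methoxy-4-[(triisopropylsilyl)oxy]phenyl}-2-{[(triisopropylsilyl)oxy]methoxy}prop-2-en-1-ol
Product: 13 (Z)-3-bromo-1-{3-methoxy-4-[(triisopropylsilyl)oxy]phenyl}-2-{[(triisopropylsilyl)oxy]methoxy}prop-1-ene
Conditions: CBr4, PPh3, 2,6-lutidine (0.2 equiv), CH2Cl2, −20 → 0 °C; used at once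
Reagents that add atoms: carbon tetrabromide, BrC(Br)(Br)Br
Why: Appel reaction: bromide displaces the alkoxyphosphonium group at the primary allylic carbon under nearly neutral conditions, with lutidine buffering traces of HBr that would attack the enol acetal; no stereocentre.

Step 8
Reactants: 4 (R)-(3,4-dimethoxyphenyl)[(2S)-oxiran-2-yl]methanol; 13 (Z)-3-bromo-1-{3-methoxy-4-[(triisopropylsilyl)oxy]phenyl}-2-{[(triisopropylsilyl)oxy]methoxy}prop-1-ene
Product: 14 (2S)-2-[(R)-(3,4-dimethoxyphenyl){[(Z)-3-{3-methoxy-4-[(triisopropylsilyl)oxy]phenyl}-2-{[(triisopropylsilyl)oxy]methoxy}prop-2-en-1-yl]oxy}methyl]oxirane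
Conditions: NaH, THF, 0 °C → rt (NaH added last to the mixture of 4 and 13)
Reagents that add atoms: none
Why: Williamson ether synthesis (SN2 at the primary allylic bromide); adding the hydride last traps the alkoxide of 4 as it forms in aprotic THF, which should suppress Payne migration of the epoxide, and C6 and C5 are not touched.

Step 9
Reactants: 14 (2S)-2-[(R)-(3,4-dimethoxyphenyl){[(Z)-3-{3-methoxy-4-[(triisopropylsilyl)oxy]phenyl}-2-{[(triisopropylsilyl)oxy]methoxy}prop-2-en-1-yl]oxy}methyl]oxirane
Product: 15 (1S,2R,5R,6S)-6-(3,4-dimethoxyphenyl)-2-{3-methoxy-4-[(triisopropylsilyl)oxy]phenyl}-1-{[(triisopropylsilyl)oxy]methoxy}-3,7-dioxabicyclo[3.3.0]octane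
Conditions: Cp2TiCl2 (10 mol %), Mn powder (20 mol %), 2,4,6-collidine·HCl (20 mol %), degassed THF (0.01 M), rt → 40 °C
Reagents that add atoms: none
Why: Cp2TiCl (trivalent titanium), kept at a low stationary concentration, opens the monosubstituted epoxide by single-electron transfer to the secondary C5 radical with C4–O3 bound to tetravalent titanium; this radical adds to C1 of the aryl enol ether in a 5-exo-trig closure (ring B, C1–C5), and the resulting 4-silyloxybenzylic C2 radical attacks O3 with loss of Cp2TiCl in a 5-exo-tet homolytic substitution (ring A, C2–O3), so the step is an isomerisation that returns the catalyst. The closest known reactions are the titanocene-mediated radical cyclisations of epoxy cinnamyl ethers to lignan tetrahydrofurans and the titanocene-catalysed tetrahydrofuran synthesis by radical substitution at a Ti–O bond; here the acceptor carbon C1 additionally carries an acetal oxygen. C6 is the only controlling element for C5 and C1: in the chair-like 5-exo transition state the veratryl group is pseudo-equatorial, which places the C4 arm trans to it and cis to the C1–C2 arm and leaves the C1 oxygen cis to H5. C2 is set in the substitution step, where the cis ring fusion is obligatory and the aryl group should take the convex face, trans to C8. The step needs 5-exo addition at C1 over 6-endo addition at C2, which the benzylic stabilisation of the C2 radical should secure, and it needs oxygen substitution to outrun capture of the C2 radical by a second Cp2TiCl, which would expel the C1 acetal oxygen by β-elimination; catalytic titanium, substoichiometric Mn and high dilution serve this. A 5-exo adduct with the C4 arm trans to C2 cannot close ring A and would be lost, so the cis preference of the chair transition state is the stereochemical requirement of the cascade.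

Step 10
Reactants: 15 (1S,2R,5R,6S)-6-(3,4-dimethoxyphenyl)-2-{3-methoxy-4-[(triisopropylsilyl)oxy]phenyl}-1-{[(triisopropylsilyl)oxy]methoxy}-3,7-dioxabicyclo[3.3.0]octane
Product: 16 (1S,2R,5R,6S)-6-(3,4-dimethoxyphenyl)-2-(4-hydroxy-3-methoxyphenyl)-3,7-dioxabicyclo[3.3.0]octan-1-ol (target)
Conditions: Bu4NF (4 equiv), AcOH (4 equiv), THF, 0 °C → rt
Reagents that add atoms: none
Why: Fluoride-induced desilylation: the aryl silyl ether gives the phenol, and the TOM acetal loses its silyl group to a hemiacetal that releases formaldehyde and the tertiary alcohol; the conditions are neither reductive, oxidative nor strongly acidic, so the benzylic ethers C2–O3 and C6–O7 and all four stereocentres should be untouched.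

Compound list
1 | veratraldehyde (3,4-dimethoxybenzaldehyde) | COc1ccc(C=O)cc1OC | starting material
2 | vinylmagnesium bromide | C=C[Mg]Br | starting material
3 | rac-1-(3,4-dimethoxyphenyl)prop-2-en-1-ol | COc1ccc(C(O)C=C)cc1OC | intermediate
4 | (R)-(3,4-dimethoxyphenyl)[(2S)-oxiran-2-yl]methanol | COc1ccc([C@@H](O)[C@@H]2CO2)cc1OC | intermediate
5 | vanillin | COc1cc(C=O)ccc1O | starting material
6 | 3-methoxy-4-[(triisopropylsilyl)oxy]benzaldehyde | COc1cc(C=O)ccc1O[Si](C(C)C)(C(C)C)C(C)C | intermediate
7 | methyl glycolate | COC(=O)CO | starting material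
8 | methyl 2-{[(triisopropylsilyl)oxy]methoxy}acetate | COC(=O)COCO[Si](C(C)C)(C(C)C)C(C)C | intermediate
9 | lithium aldolate: methyl 3-(lithiooxy)-3-{3-methoxy-4-[(triisopropylsilyl)oxy]phenyl}-2-{[(triisopropylsilyl)oxy]methoxy}propanoate (diastereomer mixture) | COC(=O)C(OCO[Si](C(C)C)(C(C)C)C(C)C)C([O-])c1ccc(O[Si](C(C)C)(C(C)C)C(C)C)c(OC)c1.[Li+] | intermediate (not isolated)
10 | mesylate: methyl 3-(methanesulfonyloxy)-3-{3-methoxy-4-[(triisopropylsilyl)oxy]phenyl}-2-{[(triisopropylsilyl)oxy]methoxy}propanoate (diastereomer mixture) | COC(=O)C(OCO[Si](C(C)C)(C(C)C)C(C)C)C(OS(C)(=O)=O)c1ccc(O[Si](C(C)C)(C(C)C)C(C)C)c(OC)c1 | intermediate (not isolated)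
11 | methyl (Z)-3-{3-methoxy-4-[(triisopropylsilyl)oxy]phenyl}-2-{[(triisopropylsilyl)oxy]methoxy}prop-2-enoate | COC(=O)/C(OCO[Si](C(C)C)(C(C)C)C(C)C)=C/c1ccc(O[Si](C(C)C)(C(C)C)C(C)C)c(OC)c1 | intermediate
12 | (Z)-3-{3-methoxy-4-[(triisopropylsilyl)oxy]phenyl}-2-{[(triisopropylsilyl)oxy]methoxy}prop-2-en-1-ol | OC/C(OCO[Si](C(C)C)(C(C)C)C(C)C)=C/c1ccc(O[Si](C(C)C)(C(C)C)C(C)C)c(OC)c1 | intermediate
13 | (Z)-3-bromo-1-{3-methoxy-4-[(triisopropylsilyl)oxy]phenyl}-2-{[(triisopropylsilyl)oxy]methoxy}prop-1-ene | BrC/C(OCO[Si](C(C)C)(C(C)C)C(C)C)=C/c1ccc(O[Si](C(C)C)(C(C)C)C(C)C)c(OC)c1 | intermediate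
14 | (2S)-2-[(R)-(3,4-dimethoxyphenyl){[(Z)-3-{3-methoxy-4-[(triisopropylsilyl)oxy]phenyl}-2-{[(triisopropylsilyl)oxy]methoxy}prop-2-en-1-yl]oxy}methyl]oxirane | COc1ccc([C@@H](OC/C(OCO[Si](C(C)C)(C(C)C)C(C)C)=C/c2ccc(O[Si](C(C)C)(C(C)C)C(C)C)c(OC)c2)[C@@H]2CO2)cc1OC | intermediate
15 | (1S,2R,5R,6S)-6-(3,4-dimethoxyphenyl)-2-{3-methoxy-4-[(triisopropylsilyl)oxy]phenyl}-1-{[(triisopropylsilyl)oxy]methoxy}-3,7-dioxabicyclo[3.3.0]octane | COc1cc([C@H]2OC[C@@H]3[C@@H](c4ccc(OC)c(OC)c4)OC[C@]23OCO[Si](C(C)C)(C(C)C)C(C)C)ccc1O[Si](C(C)C)(C(C)C)C(C)C | intermediate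
16 | (1S,2R,5R,6S)-6-(3,4-dimethoxyphenyl)-2-(4-hydroxy-3-methoxyphenyl)-3,7-dioxabicyclo[3.3.0]octan-1-ol | COc1cc([C@H]2OC[C@@H]3[C@@H](c4ccc(OC)c(OC)c4)OC[C@]23O)ccc1O | target

Total step count: 10.
Longest linear sequence: 7 steps (5 → 6 → 11 → 12 → 13 → 14 → 15 → 16; steps 3, 5, 6, 7, 8, 9, 10).

Steps most likely to fail

1. Step 9 (key step). Three processes may defeat it. The C2 benzylic radical may be captured by a second Cp2TiCl, after which the C1 acetal oxygen is lost by β-elimination. The 5-exo closure may place the C4 arm trans to C2, so that ring A cannot form. The C5 radical may attack C2 in a 6-endo closure. The fallback sets out from 14 and makes the elimination the intended course. Stoichiometric Cp2TiCl (2.5 equiv, from Cp2TiCl2 and Zn dust, THF, rt) should give the benzylidene tetrahydrofuran methanol F1 (C5 and C6 as in 15, alkene as an E/Z mixture). It would form by reductive epoxide–alkene cyclisation, capture of the benzylic radical and β-alkoxide elimination from the organotitanium. Epoxidation with dimethyldioxirane (acetone, −20 °C), expected anti to the vicinal hydroxymethyl group, gives the spiro-epoxide F2. A catalytic amount of camphorsulfonic acid should open it at the electron-rich benzylic carbon C2 with capture by the C4 hydroxyl (O3). This leaves the C1 oxygen as the free tertiary alcohol in the phenol silyl ether F3; only the cis-fused bicycle can form, and the aryl group should take the convex face. Bu4NF/AcOH then gives 16, where the fallback rejoins the route.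

2. Step 8. The epoxide may migrate within the sodium alkoxide of 4 (Payne rearrangement) before O-alkylation. The electron-rich allylic bromide 13 may also ionise and self-condense, which burdens step 7 as well. The fallback sets out from 12 (with 4) and avoids both the bromide and a stoichiometric alkoxide. Boc2O with catalytic DMAP converts 12 into the tert-butyl carbonate F4. With Pd(PPh3)4 (zerovalent palladium) in THF this carbonate should ionise with loss of CO2 to the π-allyl complex and tert-butoxide. Alcohol 4 is then deprotonated only transiently and attacks the CH2 terminus (Tsuji–Trost O-allylation of an aliphatic alcohol with an allyl tert-butyl carbonate). The fallback rejoins the route at 14.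

3. Step 2. Epoxidation of the monosubstituted alkene may be slow, enantiomeric purity may erode on the product side of the resolution, and titanium may promote opening of the epoxy alcohol. The fallback sets out from 3 and separates resolution from epoxidation. Lipase-catalysed acylation (immobilised Candida antarctica lipase B, vinyl acetate, MTBE, rt, run past half conversion) should leave (S)-1-(3,4-dimethoxyphenyl)prop-2-en-1-ol F5 and convert the other enantiomer into the (R)-acetate F6. Epoxidation of F5 with mCPBA (NaHCO3, CH2Cl2) gives 4 together with its threo isomer F7. No separation is needed, since C5 becomes a radical in step 9. Compound 4 rejoins the route directly; F7 passes through step 8 to the C5 epimer F8 of 14, which converges with the main line at 15.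

Further compounds
F1 | step 9 | [(2-(3,4-dimethoxyphenyl)-4-{[3-methoxy-4-(triisopropylsilyloxy)phenyl]methylidene}tetrahydrofuran-3-yl]methanol, C5 and C6 configured as in 15, E/Z mixture | OC[C@@H]1[C@@H](c2ccc(OC)c(OC)c2)OCC1=Cc1ccc(O[Si](C(C)C)(C(C)C)C(C)C)c(OC)c1
F2 | step 9 | spiro-epoxide of F1 (epoxide oxygen on C1 trans to the hydroxymethyl group, C2 epimer mixture) | OC[C@@H]1[C@@H](c2ccc(OC)c(OC)c2)OC[C@@]13OC3c1ccc(O[Si](C(C)C)(C(C)C)C(C)C)c(OC)c1
F3 | step 9 | (1S,2R,5R,6S)-6-(3,4-dimethoxyphenyl)-2-{3-methoxy-4-[(triisopropylsilyl)oxy]phenyl}-3,7-dioxabicyclo[3.3.0]octan-1-ol | COc1cc([C@H]2OC[C@@H]3[C@@H](c4ccc(OC)c(OC)c4)OC[C@]23O)ccc1O[Si](C(C)C)(C(C)C)C(C)C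
F4 | step 8 | tert-butyl (Z)-3-{3-methoxy-4-[(triisopropylsilyl)oxy]phenyl}-2-{[(triisopropylsilyl)oxy]methoxy}prop-2-en-1-yl carbonate | CC(C)(C)OC(=O)OC/C(OCO[Si](C(C)C)(C(C)C)C(C)C)=C/c1ccc(O[Si](C(C)C)(C(C)C)C(C)C)c(OC)c1
F5 | step 2 | (S)-1-(3,4-dimethoxyphenyl)prop-2-en-1-ol | COc1ccc([C@@H](O)C=C)cc1OC
F6 | step 2 | (R)-1-(3,4-dimethoxyphenyl)prop-2-en-1-yl acetate | COc1ccc([C@H](OC(C)=O)C=C)cc1OC
F7 | step 2 | (R)-(3,4-dimethoxyphenyl)[(2R)-oxiran-2-yl]methanol (threo) | COc1ccc([C@@H](O)[C@H]2CO2)cc1OC
F8 | step 2 | (2R)-2-[(R)-(3,4-dimethoxyphenyl){[(Z)-3-{3-methoxy-4-[(triisopropylsilyl)oxy]phenyl}-2-{[(triisopropylsilyl)oxy]methoxy}prop-2-en-1-yl]oxy}methyl]oxirane | COc1ccc([C@@H](OC/C(OCO[Si](C(C)C)(C(C)C)C(C)C)=C/c2ccc(O[Si](C(C)C)(C(C)C)C(C)C)c(OC)c2)[C@H]2CO2)cc1OC
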